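Ring B (C-5, C-6, C-8, C-9, C-10) plus its exocyclic carboxyl C-7 is read as a contracted cyclohexanone: C-7 is the former ring carbonyl, flanked by quaternary C-8 and by C-6. The six-membered ring is the carbocycle of 2-allyl-1,4-benzoquinone, which first acts twice as a dienophile (cyclopentadiene as a removable shield, then a 2,3-disiloxybutadiene for ring C) and then as Michael acceptor for the C-19/C-10 lactone. A photochemical Wolff rearrangement of the tricyclic lactone α-diazoketone moves C-8 from C-7 to C-6, contracts the ring to ring B and releases C-7 as an ester in one operation.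

Key step: step 8

Remark: atoms of all intermediates carry the numbers they have in the target (C-1 to C-19; before step 8 the six-membered ring is C-5, C-6, C-7, C-8, C-9, C-10); β is the face of H-5, H-9 and C-15, α the face of the lactone bridge. The target is named 12α-hydroxygibberellic acid: its 12-OH lies on the face of ring C opposite to the C-15/C-16 bridge, cis to the 13-OH.
Remark: cyclopentadiene (3) is cracked from commercial dicyclopentadiene just before use.
Assumption: the enantiomer of the oxazaborolidinium catalyst in step 2 is chosen so that 4 is formed in the drawn configuration.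

Step 1
Reactants: 1 2-allylphenol
Product: 2 2-allyl-1,4-benzoquinone
Conditions: K2[ON(SO3)2] (2.2 equiv), KH2PO4, H2O/acetone, 0 °C → rt
Reagents that add atoms: potassium nitrosodisulfonate, [K+].[K+].[O]N(S(=O)(=O)[O-])S(=O)(=O)[O-]
Why: Teuber oxidation, in which the nitroxyl radical converts a phenol with a free para position into the para-quinone under buffered conditions that leave the allyl group untouched; no stereocentre is formed.

Step 2
Reactants: 2 2-allyl-1,4-benzoquinone, 3 cyclopentadiene
Product: 4 endo cyclopentadiene adduct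
Conditions: 3,3-diphenyl-1-(2-methylphenyl)tetrahydro-1H,3H-pyrrolo[1,2-c][1,3,2]oxazaborole·HN(SO2CF3)2 (10 mol %, used as whichever enantiomer delivers (4aR,5S,8R,8aS)-4), CH2Cl2, −78 °C
Reagents that add atoms: none
Why: Catalytic enantioselective Diels–Alder reaction in which the diene adds endo to the unsubstituted, more reactive C=C of the Lewis acid-bound quinone from the unshielded face, setting the four temporary stereocentres in one sense and leaving the allyl-bearing C=C as the only dienophile.

Step 3
Reactants: 5 butane-2,3-dione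
Product: 6 2,3-bis(tert-butyldimethylsilyloxy)buta-1,3-diene
Conditions: t-BuMe2SiOTf (2.2 equiv), Et3N, CH2Cl2, 0 °C → rt
Reagents that add atoms: tert-butyldimethylsilyl triflate, CC(C)(C)[Si](C)(C)OS(=O)(=O)C(F)(F)F
Why: Double soft enolisation and O-silylation of the 1,2-diketone gives the electron-rich diene; no stereocentre is formed.

Step 4
Reactants: 4 endo cyclopentadiene adduct, 6 2,3-bis(tert-butyldimethylsilyloxy)buta-1,3-diene
Product: 7 bis-adduct
Conditions: toluene, 100 °C, sealed tube
Reagents that add atoms: none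
Why: Thermal Diels–Alder reaction of the symmetrical diene (no regiochemical issue) with the remaining enedione C=C from the convex face, syn to H-5/H-6 and anti to the norbornene, which creates quaternary C-8 (allyl = C-15 to C-17) and C-9 cis to each other with the absolute sense relayed from 4.

Step 5
Reactants: 7 bis-adduct
Product: 8 cis-fused enedione
Conditions: Ph2O, 250 °C, N2 stream
Reagents that add atoms: none
Why: Thermal retro-Diels–Alder reaction expels volatile cyclopentadiene and restores the C-5=C-6 enedione double bond, while C-8 and C-9, which take no part in the cycloreversion, keep their configuration.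

Step 6
Reactants: 8 cis-fused enedione, 9 vinylmagnesium bromide, 10 propanoic anhydride
Product: 12 tertiary propanoate of the C-10 alcohol, via bromomagnesium alkoxide 11 (not isolated)
Conditions: CeCl3, THF, −78 °C; then (EtCO)2O, DMAP, −78 → 0 °C
Reagents that add atoms: none
Why: 1,2-Addition of the weakly basic vinylcerium reagent to the less hindered enedione carbonyl (C-10, next to C-9–H and not next to quaternary C-8) from the convex β face anti to ring C sets C-10 with its oxygen α, and the tertiary alkoxide is acylated in the same flask.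

Step 7
Reactants: 12 tertiary propanoate of the C-10 alcohol
Product: 15 tricyclic lactone α-diazoketone, via lithium enolate 13 (not isolated), via trifluoroacetyl ketone 14 (not isolated)
Conditions: LiN(SiMe3)2, THF, −78 → −40 °C; CF3CO2CH2CF3, −78 °C; then MeSO2N3, Et3N, H2O, MeCN, rt
Reagents that add atoms: methanesulfonyl azide, CS(=O)(=O)N=[N+]=[N-]
Why: Intramolecular 5-exo-trig Michael addition of the propanoate enolate to C-5 forges C-4–C-5 and the cis-fused γ-lactone (H-5 β, fixed by the C-10–O tether; C-4 still epimeric), and the ketone enolate so formed is C-trifluoroacetylated and taken through detrifluoroacetylative Regitz diazo transfer, which can only reach C-6 because C-8 is quaternary.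

Step 8
Reactants: 15 tricyclic lactone α-diazoketone
Product: 17 ring-contracted 2-(trimethylsilyl)ethyl ester, via ketene 16 (not isolated)
Conditions: hν (>300 nm, Pyrex), Me3SiCH2CH2OH, THF, rt; then KOt-Bu (0.2 equiv), 0 °C
Reagents that add atoms: 2-(trimethylsilyl)ethanol, C[Si](C)(C)CCO
Why: Photolysis expels N2 from the cyclic, s-Z-locked α-diazoketone while C-8 migrates in concert from the carbonyl carbon to C-6 (Wolff rearrangement), so that the six-membered ring becomes ring B and the former ring carbonyl leaves the ring as ketene carbon C-7, which the alcohol traps as the ester. The closest known reaction type is the photochemical Wolff ring contraction of cyclic α-diazoketones. No ring is closed by joining two chain ends: ring B arises from the 1,2-shift alone. C-8 migrates with retention, and the new stereocentre C-6 is set under thermodynamic control by the alkoxide equilibration, the ester settling on the β face trans to C-4. The step needs rearrangement to win over carbene cyclopropanation of the allyl or vinyl group and over C–H insertion, which the concerted pathway of the s-Z diazoketone and the absence of a metal catalyst secure, and the site of contraction is fixed because C-8 is the only ring atom on the carbonyl carbon besides C-6.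

Step 9
Reactants: 17 ring-contracted 2-(trimethylsilyl)ethyl ester, 18 acrolein
Product: 20 C-3 silyl ether of the aldol adduct, via lithium aldolate 19 (not isolated)
Conditions: LiN(i-Pr)2 (1.1 equiv), THF, −78 °C; acrolein; then t-BuMe2SiOTf, 2,6-lutidine, −78 → −40 °C
Reagents that add atoms: tert-butyldimethylsilyl triflate, CC(C)(C)[Si](C)(C)OS(=O)(=O)C(F)(F)F
Why: Aldol addition of the lactone lithium enolate (the lactone α-H is more acidic and less hindered than H-6 of the ester) to acrolein on the convex face cis to the C-10 vinyl group makes C-4 quaternary, a closed Zimmerman–Traxler transition state with the methyl cis to the enolate oxygen should place O-3 cis to C-18 (3β), and the aldolate is silylated before retro-aldol cleavage can occur.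

Step 10
Reactants: 20 C-3 silyl ether of the aldol adduct
Product: 21 ring D ketone
Conditions: Pd(OAc)2 (10 mol %), O2 (1 atm), DMSO, 45 °C
Reagents that add atoms: none
Why: Proposed new method: palladium diacetate is expected to bind the unhindered allyl alkene, the ene-diol disilyl ether then attacks as a silyl enol ether through C-13 in the 5-exo mode (attack through C-12 would need a 6-exo closure to a bicyclo[2.2.2]octane), the C-12 siloxy group collapses to the ketone with loss of its silyl group, and β-hydride elimination from C-16 leaves the exocyclic C-16=C-17 methylene while zerovalent palladium is reoxidised by O2; C-13 is set by the tether (new bond β, O-13 α); the closest known reaction type is the palladium-mediated oxidative cycloalkenylation of silyl enol ethers bearing a pendant alkene (Saegusa-type chemistry), which has not been shown on a 1,2-bis(silyloxy)alkene.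

Step 11
Reactants: 21 ring D ketone
Product: 22 protected 12-oxo gibberellin
Conditions: second-generation Hoveyda–Grubbs catalyst (5 mol %), toluene, 80 °C
Reagents that add atoms: none
Why: Ring-closing metathesis of the vinyl groups on C-10 and C-3, held cis on the lactone ring, closes ring A as the C-1=C-2 cyclohexene with loss of ethene, the 1,1-disubstituted exocyclic methylene being too hindered to take part; no stereocentre is formed.

Step 12
Reactants: 22 protected 12-oxo gibberellin
Product: 23 protected 12α-hydroxygibberellic acid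
Conditions: LiBH(s-Bu)3, THF, −78 °C
Reagents that add atoms: none
Why: Ketone reduction by the bulky borohydride from the equatorial β side, the axial approach being blocked by the syn-axial C-9–C-10 bond, should give the axial 12α-alcohol cis to O-13, while lactone and ester are inert at this temperature.

Step 13
Reactants: 23 protected 12α-hydroxygibberellic acid
Product: 24 12α-hydroxygibberellic acid (the target gibberellin)
Conditions: Bu4NF, AcOH, THF, 0 °C → rt; work-up at pH 3
Reagents that add atoms: none
Why: Fluoride cleaves both silyl ethers and fragments the 2-(trimethylsilyl)ethyl ester to the carboxylate, the acetic acid buffer preventing base-induced lactone migration in ring A; no stereocentre is touched.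

Compound list
1 | 2-allylphenol | C=CCc1ccccc1O | starting material
2 | 2-allyl-1,4-benzoquinone | C=CCC1=CC(=O)C=CC1=O | intermediate
3 | cyclopenta-1,3-diene | C1=CCC=C1 | starting material
4 | (4aR,5S,8R,8aS)-2-allyl-4a,5,8,8a-tetrahydro-5,8-methanonaphthalene-1,4-dione (endo adduct) | C=CCC1=CC(=O)[C@@H]2[C@@H]3C=C[C@@H](C3)[C@@H]2C1=O | intermediate
5 | butane-2,3-dione | CC(=O)C(C)=O | starting material
6 | 2,3-bis(tert-butyldimethylsilyloxy)buta-1,3-diene | C=C(O[Si](C)(C)C(C)(C)C)C(=C)O[Si](C)(C)C(C)(C)C | intermediate
7 | 4a-allyl-2,3-bis(tert-butyldimethylsilyloxy)-1,4,4a,5,8,8a,9a,10a-octahydro-5,8-methanoanthracene-9,10-dione; both ring fusions cis, norbornene endo, ring C on the face of the central ring opposite to the norbornene, allyl and H-9 on the norbornene side | C=CC[C@]23CC(O[Si](C)(C)C(C)(C)C)=C(O[Si](C)(C)C(C)(C)C)C[C@H]2C(=O)[C@@H]4[C@@H]5C=C[C@@H](C5)[C@@H]4C3=O | intermediate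
8 | (4aR,8aS)-8a-allyl-6,7-bis(tert-butyldimethylsilyloxy)-4a,5,8,8a-tetrahydronaphthalene-1,4-dione (cis-fused; allyl on C-8 and H-9 both β) | C=CC[C@]23CC(O[Si](C)(C)C(C)(C)C)=C(O[Si](C)(C)C(C)(C)C)C[C@H]2C(=O)C=CC3=O | intermediate
9 | vinylmagnesium bromide | C=C[Mg]Br | starting material
10 | propanoic anhydride | CCC(=O)OC(=O)CC | starting material
11 | bromomagnesium salt of the C-10 tertiary alkoxide from vinyl addition to 8 (vinyl β, oxygen α) | C=CC[C@]23CC(O[Si](C)(C)C(C)(C)C)=C(O[Si](C)(C)C(C)(C)C)C[C@H]2[C@@](C=C)([O-])C=CC3=O.[Mg+2].[Br-] | intermediate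
12 | 8a-allyl-6,7-bis(tert-butyldimethylsilyloxy)-1-oxo-4-vinyl-1,4,4a,5,8,8a-hexahydronaphthalen-4-yl propanoate; vinyl β (cis to H-9 and to the allyl group), propanoyloxy α | C=CC[C@]23CC(O[Si](C)(C)C(C)(C)C)=C(O[Si](C)(C)C(C)(C)C)C[C@H]2[C@@](C=C)(OC(=O)CC)C=CC3=O | intermediate
13 | lithium C-6/C-7 enolate of the tricyclic 19,10-lactone ketone (Michael adduct; H-5 β, C-4 epimers) | C=CC[C@]23CC(O[Si](C)(C)C(C)(C)C)=C(O[Si](C)(C)C(C)(C)C)C[C@H]2[C@@]4(C=C)OC(=O)C(C)[C@H]4C=C3[O-].[Li+] | intermediate
14 | 6-trifluoroacetyl derivative of the tricyclic 19,10-lactone 7-ketone (C-4 and C-6 epimers) | C=CC[C@]23CC(O[Si](C)(C)C(C)(C)C)=C(O[Si](C)(C)C(C)(C)C)C[C@H]2[C@@]4(C=C)OC(=O)C(C)[C@H]4C(C(=O)C(F)(F)F)C3=O | intermediate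
15 | tricyclic 19,10-lactone 6-diazo-7-ketone: 8-allyl (β), 10-vinyl (β), H-5 and H-9 β, 12,13-bis(tert-butyldimethylsilyloxy)-12-ene, C-4 epimers | C=CC[C@]23CC(O[Si](C)(C)C(C)(C)C)=C(O[Si](C)(C)C(C)(C)C)C[C@H]2[C@@]4(C=C)OC(=O)C(C)[C@H]4C(=[N+]=[N-])C3=O | intermediate
16 | ketene with contracted ring B (C-6=C-7=O) | C=CC[C@]23CC(O[Si](C)(C)C(C)(C)C)=C(O[Si](C)(C)C(C)(C)C)C[C@H]2[C@@]4(C=C)OC(=O)C(C)[C@H]4C3=C=O | intermediate
17 | 2-(trimethylsilyl)ethyl ester with ring B as cyclopentane: C-7 ester β on C-6, 19,10-lactone α, 8-allyl and 10-vinyl β, 12,13-bis(tert-butyldimethylsilyloxy)-12-ene, C-4 epimers | C=CC[C@]23CC(O[Si](C)(C)C(C)(C)C)=C(O[Si](C)(C)C(C)(C)C)C[C@H]2[C@@]4(C=C)OC(=O)C(C)[C@H]4[C@@H]3C(=O)OCC[Si](C)(C)C | intermediate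
18 | acrolein (prop-2-enal) | C=CC=O | starting material
19 | lithium aldolate of 17 with acrolein (C-4 quaternary, O-3 β) | C=CC[C@]23CC(O[Si](C)(C)C(C)(C)C)=C(O[Si](C)(C)C(C)(C)C)C[C@H]2[C@@]4(C=C)OC(=O)[C@](C)([C@@H]([O-])C=C)[C@H]4[C@@H]3C(=O)OCC[Si](C)(C)C.[Li+] | intermediate
20 | aldol adduct as its 3β-tert-butyldimethylsilyl ether: C-4 bears methyl C-18 and the CH(OSi)CH=CH2 group cis to the C-10 vinyl group; otherwise as 17 | C=CC[C@]23CC(O[Si](C)(C)C(C)(C)C)=C(O[Si](C)(C)C(C)(C)C)C[C@H]2[C@@]4(C=C)OC(=O)[C@](C)([C@@H](O[Si](C)(C)C(C)(C)C)C=C)[C@H]4[C@@H]3C(=O)OCC[Si](C)(C)C | intermediate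
21 | ring D ketone: bicyclo[3.2.1]octane with C-13–C-16 bond, 16-methylene, 13α-tert-butyldimethylsilyloxy, 12-oxo; ring A still open (10-vinyl, 3-vinyl carbinol silyl ether) | C=C1C[C@]23C[C@@]1(O[Si](C)(C)C(C)(C)C)C(=O)C[C@H]2[C@@]4(C=C)OC(=O)[C@](C)([C@@H](O[Si](C)(C)C(C)(C)C)C=C)[C@H]4[C@@H]3C(=O)OCC[Si](C)(C)C | intermediate
22 | 3,13-bis-O-(tert-butyldimethylsilyl)-12-oxogibberellic acid 2-(trimethylsilyl)ethyl ester | C=C1C[C@]23C[C@@]1(O[Si](C)(C)C(C)(C)C)C(=O)C[C@H]2[C@@]12C=C[C@H](O[Si](C)(C)C(C)(C)C)[C@@](C)(C(=O)O1)[C@H]2[C@@H]3C(=O)OCC[Si](C)(C)C | intermediate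
23 | 3,13-bis-O-(tert-butyldimethylsilyl)-12α-hydroxygibberellic acid 2-(trimethylsilyl)ethyl ester (12-OH cis to O-13) | C=C1C[C@]23C[C@@]1(O[Si](C)(C)C(C)(C)C)[C@@H](O)C[C@H]2[C@@]12C=C[C@H](O[Si](C)(C)C(C)(C)C)[C@@](C)(C(=O)O1)[C@H]2[C@@H]3C(=O)OCC[Si](C)(C)C | intermediate
24 | 12α-hydroxygibberellic acid, the target gibberellin (12-OH cis to 13-OH, on the face of ring C opposite to the C-15/C-16 bridge) | C=C1C[C@]23C[C@@]1(O)[C@@H](O)C[C@H]2[C@@]12C=C[C@H](O)[C@@](C)(C(=O)O1)[C@H]2[C@@H]3C(=O)O | target

Total step count: 13. Longest linear sequence: 12 steps (steps 1, 2 and 4 to 13; step 3 is a one-step branch).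

Steps most likely to fail

Step 10 (proposed new method). The ene-diol disilyl ether may be dehydrogenated or oxidised to the 1,2-diketone by divalent palladium instead of forming the C-13–C-16 bond, or it may close in the 6-exo mode through C-12. The fallback sets out from 20 and returns at 21; it replaces the oxidative cyclisation by an aldol construction of the same bond. Wacker oxidation (PdCl2, CuCl, O2, DMF/H2O) of the allyl group, the only terminal alkene without an allylic oxygen or a neighbouring quaternary carbon, gives the methyl ketone F1. An intramolecular Mukaiyama aldol addition (TiCl4, CH2Cl2, −78 °C) of the 1,2-bis(silyloxy)alkene through C-13 to the C-16 ketone then gives the tertiary alcohol F2 with the C-12 ketone set free. Dehydration with the Burgess reagent to the exocyclic alkene gives 21.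

Step 9. Facial discrimination at the aldehyde may be poor, giving both C-3 epimers, and proton transfer may erode the aldolate before it is trapped. The fallback sets out from 17 and returns at 20; it sets C-3 by reagent control instead of by the aldol transition state. The aldol addition is run without silyl trap to give the free aldol F3 as a C-3 mixture, Dess–Martin periodinane gives the vinyl ketone F4, and Corey–Bakshi–Shibata reduction (oxazaborolidine chosen to differentiate the quaternary C-4 from the vinyl group) gives the 3β-allylic alcohol F5. Silylation (t-BuMe2SiOTf, 2,6-lutidine) gives 20.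

Step 6. Acylation of the hindered tertiary alkoxide may be slow, so that enolisation of the anhydride or attack at the second carbonyl competes. The fallback sets out from 8 and returns at 15; it forms the lactone by reductive enolate generation instead of deprotonation. Vinylcerium addition with aqueous work-up gives the tertiary alcohol F6, the more reactive 2-bromopropanoyl bromide (pyridine, DMAP) gives the α-bromo ester F7, and SmI2 (THF, −78 °C) generates the samarium enolate, which closes C-4–C-5 by Reformatsky-type 5-exo conjugate addition to give the lactone ketone F8. Trifluoroacetylation (LiN(SiMe3)2, CF3CO2CH2CF3) and diazo transfer (MeSO2N3, Et3N) then give 15.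

Further compounds
F1 | step 10 | methyl ketone from Wacker oxidation of the allyl group of 20 (C-16 ketone) | CC(=O)C[C@]23CC(O[Si](C)(C)C(C)(C)C)=C(O[Si](C)(C)C(C)(C)C)C[C@H]2[C@@]4(C=C)OC(=O)[C@](C)([C@@H](O[Si](C)(C)C(C)(C)C)C=C)[C@H]4[C@@H]3C(=O)OCC[Si](C)(C)C
F2 | step 10 | aldol product with ring D closed: 16-hydroxy-16-methyl, 13-silyloxy, 12-oxo (C-16 epimers) | CC1(O)C[C@]23C[C@@]1(O[Si](C)(C)C(C)(C)C)C(=O)C[C@H]2[C@@]4(C=C)OC(=O)[C@](C)([C@@H](O[Si](C)(C)C(C)(C)C)C=C)[C@H]4[C@@H]3C(=O)OCC[Si](C)(C)C
F3 | step 9 | free acrolein aldol adduct of 17 (C-3 epimers) | C=CC[C@]23CC(O[Si](C)(C)C(C)(C)C)=C(O[Si](C)(C)C(C)(C)C)C[C@H]2[C@@]4(C=C)OC(=O)[C@](C)(C(O)C=C)[C@H]4[C@@H]3C(=O)OCC[Si](C)(C)C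
F4 | step 9 | C-3 vinyl ketone | C=CC[C@]23CC(O[Si](C)(C)C(C)(C)C)=C(O[Si](C)(C)C(C)(C)C)C[C@H]2[C@@]4(C=C)OC(=O)[C@](C)(C(=O)C=C)[C@H]4[C@@H]3C(=O)OCC[Si](C)(C)C
F5 | step 9 | 3β-allylic alcohol | C=CC[C@]23CC(O[Si](C)(C)C(C)(C)C)=C(O[Si](C)(C)C(C)(C)C)C[C@H]2[C@@]4(C=C)OC(=O)[C@](C)([C@@H](O)C=C)[C@H]4[C@@H]3C(=O)OCC[Si](C)(C)C
F6 | step 6 | C-10 tertiary alcohol from vinyl addition to 8 (vinyl β, OH α) | C=CC[C@]23CC(O[Si](C)(C)C(C)(C)C)=C(O[Si](C)(C)C(C)(C)C)C[C@H]2[C@@](C=C)(O)C=CC3=O
F7 | step 6 | 2-bromopropanoate of F6 (epimers at the bromine-bearing carbon) | C=CC[C@]23CC(O[Si](C)(C)C(C)(C)C)=C(O[Si](C)(C)C(C)(C)C)C[C@H]2[C@@](C=C)(OC(=O)C(C)Br)C=CC3=O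
F8 | step 6 | tricyclic 19,10-lactone 7-ketone (neutral Michael-type adduct, C-4 epimers) | C=CC[C@]23CC(O[Si](C)(C)C(C)(C)C)=C(O[Si](C)(C)C(C)(C)C)C[C@H]2[C@@]4(C=C)OC(=O)C(C)[C@H]4CC3=O
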